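**Retrosynthetic overview**

1. The target comes from the (2S)-5,7-bis(MOM) flavanone 19 by removal of the two MOM acetals. Rings A (benzo ring) and B (4-geranyloxyphenyl) are bought as benzene rings; ring C (the pyranone) is the only ring made.
2. Key disconnection: ring C is opened at O1–C8a and at C4–C4a in one cut, giving 3,5-bis(methoxymethoxy)benzyne 16 (ring A) and the (S)-β-silyloxy Weinreb amide 14 (chain O1–C2–C3–C4 carrying ring B). Forward, this is an aryne annulation: alkoxide addition, then intramolecular acyl substitution.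
3. Enabling feature: on ring A the ether oxygen O1 (on C8a) and the acyl carbon C4 (on C4a) sit on adjacent carbons, the 1,2-pattern of an aryne, and the C5 oxygen next to C4a steers O1 to C8a. The chain O1–C2–C3–C4 is an aldol (β-hydroxy acid) unit whose oxygen nucleophile and acyl electrophile span exactly the six-membered ring C.
4. C2 is set before the key step by asymmetric transfer hydrogenation of β-keto amide 12, made from methyl 4-hydroxybenzoate, geranyl bromide and N-methoxy-N-methylacetamide.
5. Aryne precursor 6 comes from phloroglucinol: bis-MOM ether, ortho-bromination, one-pot silylation/retro-Brook shift/triflation.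

Key step: step 8

Remark: the target is taken as (2S)-naringenin 4'-O-geranyl ether with a 2E geranyl group. Chromanone numbering (O1, C2, C3, C4, C4a, C5–C8, C8a) is used throughout, and all amounts are planned quantities.

**Route**

Step 1
Reactants: 1 phloroglucinol (benzene-1,3,5-triol)
Product: 2 3,5-bis(methoxymethoxy)phenol
Conditions: NaH (2.0 equiv), MOMCl (2.0 equiv), DMF, 0 °C → rt
Reagents that add atoms: chloromethyl methyl ether (MOMCl), COCCl
Why: Statistical double Williamson O-alkylation of the symmetric triphenol, the bis-ether being separated by chromatography from the mono- and tris-ethers.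

Step 2
Reactants: 2 3,5-bis(methoxymethoxy)phenol
Product: 3 2-bromo-3,5-bis(methoxymethoxy)phenol
Conditions: NBS (1.0 equiv), i-Pr2NH (0.1 equiv), CH2Cl2, −78 °C
Reagents that add atoms: N-bromosuccinimide, O=C1CCC(=O)N1Br
Why: Amine-mediated ortho-selective electrophilic bromination of a phenol (hydrogen-bond-directed delivery of bromine next to the free hydroxyl), the para isomer being removed by chromatography.

Step 3
Reactants: 3 2-bromo-3,5-bis(methoxymethoxy)phenol
Product: 6 3,5-bis(methoxymethoxy)-2-(trimethylsilyl)phenyl trifluoromethanesulfonate, via aryl silyl ether 4 (not isolated), via lithium silylphenoxide 5 (not isolated)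
Conditions: HMDS, THF, 70 °C, then evaporation; n-BuLi (1.1 equiv), THF, −100 → −78 °C; Tf2O (1.2 equiv), −100 °C → rt
Reagents that add atoms: hexamethyldisilazane, C[Si](C)(C)N[Si](C)(C)C; trifluoromethanesulfonic anhydride, O=S(=O)(OS(=O)(=O)C(F)(F)F)C(F)(F)F
Why: The standard one-pot synthesis of ortho-silylaryl triflates: O-silylation, bromine–lithium exchange (faster than any ortho-metalation), anionic 1,3 O→C silyl shift (retro-Brook rearrangement) to phenoxide 5 and O-triflation, none of which touches the MOM acetals.

Step 4
Reactants: 7 methyl 4-hydroxybenzoate; 8 geranyl bromide ((2E)-1-bromo-3,7-dimethylocta-2,6-diene)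
Product: 9 methyl 4-{[(2E)-3,7-dimethylocta-2,6-dien-1-yl]oxy}benzoate
Conditions: K2CO3, DMF, rt
Reagents that add atoms: none
Why: Williamson O-alkylation (SN2 of the phenoxide at the primary allylic bromide), which keeps the 2E alkene geometry.

Step 5
Reactants: 9 methyl 4-(geranyloxy)benzoate; 10 N-methoxy-N-methylacetamide
Product: 12 3-(4-{[(2E)-3,7-dimethylocta-2,6-dien-1-yl]oxy}phenyl)-N-methoxy-N-methyl-3-oxopropanamide, via lithium amide enolate 11 (not isolated)
Conditions: LiN(i-Pr)2 (2.2 equiv), 10 (2.2 equiv), THF, −78 °C; then 9, −78 → 0 °C; 1 M HCl, 0 °C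
Reagents that add atoms: none
Why: Crossed Claisen condensation of the preformed lithium enolate of a Weinreb acetamide with a non-enolisable aryl ester, the second equivalent of enolate deprotonating the β-keto amide and so driving the condensation and shielding the product.

Step 6
Reactants: 12 β-keto Weinreb amide
Product: 13 (3S)-3-(4-{[(2E)-3,7-dimethylocta-2,6-dien-1-yl]oxy}phenyl)-3-hydroxy-N-methoxy-N-methylpropanamide
Conditions: RuCl(p-cymene)[(S,S)-TsDPEN] (1 mol %), HCO2H/Et3N (5:2), CH2Cl2, rt
Reagents that add atoms: none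
Why: Noyori–Ikariya asymmetric transfer hydrogenation of an aryl ketone, in which the (S,S)-ligand directs hydride to the Re face of the C=O through the CH/π-organised outer-sphere transition state (as for acetophenone) to give the (S)-carbinol, while the trisubstituted alkenes and the N–O bond are not reduced.

Step 7
Reactants: 13 (S)-β-hydroxy Weinreb amide
Product: 14 (3S)-3-(4-{[(2E)-3,7-dimethylocta-2,6-dien-1-yl]oxy}phenyl)-N-methoxy-N-methyl-3-(trimethylsilyloxy)propanamide
Conditions: 1-(trimethylsilyl)imidazole (1.3 equiv), CH2Cl2, rt; filtration through Et3N-deactivated silica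
Reagents that add atoms: 1-(trimethylsilyl)imidazole, C[Si](C)(C)n1ccnc1
Why: Neutral O-silylation of a secondary alcohol with a silylimidazole, giving the latent, proton-free alkoxide needed in step 8 without involving the stereocentre.

Step 8
Reactants: 14 (S)-β-silyloxy Weinreb amide; 6 3,5-bis(methoxymethoxy)-2-(trimethylsilyl)phenyl trifluoromethanesulfonate
Product: 19 (2S)-2-(4-{[(2E)-3,7-dimethylocta-2,6-dien-1-yl]oxy}phenyl)-5,7-bis(methoxymethoxy)chroman-4-one, via potassium alkoxide 15 (not isolated), via aryne 16 (not isolated), via aryl anion 17 (not isolated), via hemiaminal alkoxide 18 (not isolated)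
Conditions: spray-dried KF (3.5 equiv), 18-crown-6 (3.5 equiv), THF, 0 °C; 6 (1.4 equiv) added over 2 h, 0 °C → rt; then sat. aq. NH4Cl, 0 °C
Reagents that add atoms: none
Why: Proposed new method: fluoride strips both silyl groups, so the potassium alkoxide 15 (no proton source present) adds to the aryne carbon of 16 that is meta to both MOM ethers, and the aryl anion 17 so formed, stabilised inductively and by chelation through the flanking MOM ether, attacks the Weinreb carbonyl to give the hemiaminal alkoxide 18, which releases the C4 ketone only on aqueous quench. The closest known reaction type is the fluoride-mediated aryne annulation of methyl salicylates to xanthones (phenoxide addition, then acyl substitution by the aryl anion), supported by aryne insertion into amide N–C(=O) bonds and the aryne acyl-alkylation of β-keto esters, but an aliphatic β-alkoxy amide has not been used in this role. Ring C is closed by a 6-exo-trig acyl substitution that follows the intermolecular O1–C8a bond formation. No new stereocentre survives the step: C2 comes from step 6 and is untouched because its C–O bond is never broken, and the amide (unlike an ester or a ketone) disfavours retro-aldol cleavage of 15 and keeps the ketone masked against base-induced E1cB opening until the quench. The step needs regioselectivity in the aryne addition, which the oxygen next to the aryne bond secures through the known distortion and inductive bias of 3-alkoxyarynes (as in acyl-alkylations of 3,5-dialkoxybenzynes). It also needs the aryl anion to add to the carbonyl faster than it abstracts a proton, which the aprotic medium, the silyl ether in place of the free alcohol and the weakly acidic amide α-hydrogens favour.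

Step 9
Reactants: 19 (2S)-5,7-bis(methoxymethoxy) flavanone
Product: 20 (2S)-2-(4-{[(2E)-3,7-dimethylocta-2,6-dien-1-yl]oxy}phenyl)-5,7-dihydroxychroman-4-one (target)
Conditions: 3 M aq. HCl/MeOH/THF (1:4:2), rt
Reagents that add atoms: none
Why: Acid-catalysed acetal exchange with methanol, in which both MOM groups sit on phenols that are good leaving groups (ortho and para to the C4 carbonyl), ring C cannot open by the base-induced E1cB path so C2 is kept, and the geranyl aryl ether should tolerate dilute methanolic acid at room temperature.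

**Compound list**

1 | phloroglucinol | Oc1cc(O)cc(O)c1 | starting material
2 | 3,5-bis(methoxymethoxy)phenol | Oc1cc(OCOC)cc(OCOC)c1 | intermediate
3 | 2-bromo-3,5-bis(methoxymethoxy)phenol | Oc1cc(OCOC)cc(OCOC)c1Br | intermediate
4 | [2-bromo-3,5-bis(methoxymethoxy)phenoxy]trimethylsilane | C[Si](C)(C)Oc1cc(OCOC)cc(OCOC)c1Br | intermediate
5 | lithium 3,5-bis(methoxymethoxy)-2-(trimethylsilyl)phenoxide | [Li+].[O-]c1cc(OCOC)cc(OCOC)c1[Si](C)(C)C | intermediate
6 | 3,5-bis(methoxymethoxy)-2-(trimethylsilyl)phenyl trifluoromethanesulfonate | C[Si](C)(C)c1c(OS(=O)(=O)C(F)(F)F)cc(OCOC)cc1OCOC | intermediate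
7 | methyl 4-hydroxybenzoate | COC(=O)c1ccc(O)cc1 | starting material
8 | geranyl bromide | CC(C)=CCC/C(C)=C/CBr | starting material
9 | methyl 4-{[(2E)-3,7-dimethylocta-2,6-dien-1-yl]oxy}benzoate | CC(C)=CCC/C(C)=C/COc1ccc(C(=O)OC)cc1 | intermediate
10 | N-methoxy-N-methylacetamide | CC(=O)N(C)OC | starting material
11 | lithium enolate of N-methoxy-N-methylacetamide | [Li+].[O-]C(=C)N(C)OC | intermediate
12 | 3-[4-(geranyloxy)phenyl]-N-methoxy-N-methyl-3-oxopropanamide | CC(C)=CCC/C(C)=C/COc1ccc(C(=O)CC(=O)N(C)OC)cc1 | intermediate
13 | (3S)-3-[4-(geranyloxy)phenyl]-3-hydroxy-N-methoxy-N-methylpropanamide | CC(C)=CCC/C(C)=C/COc1ccc([C@H](CC(=O)N(C)OC)O)cc1 | intermediate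
14 | (3S)-3-[4-(geranyloxy)phenyl]-N-methoxy-N-methyl-3-(trimethylsilyloxy)propanamide | CC(C)=CCC/C(C)=C/COc1ccc([C@H](CC(=O)N(C)OC)O[Si](C)(C)C)cc1 | intermediate
15 | potassium (1S)-1-[4-(geranyloxy)phenyl]-3-[methoxy(methyl)amino]-3-oxopropan-1-olate | CC(C)=CCC/C(C)=C/COc1ccc([C@H](CC(=O)N(C)OC)[O-])cc1.[K+] | intermediate
16 | 3,5-bis(methoxymethoxy)benzyne | COCOC1=CC(OCOC)=CC#C1 | intermediate
17 | (3S)-3-[4-(geranyloxy)phenyl]-N-methoxy-N-methyl-3-[3,5-bis(methoxymethoxy)-2-potassiophenoxy]propanamide | CC(C)=CCC/C(C)=C/COc1ccc([C@H](CC(=O)N(C)OC)Oc2cc(OCOC)cc(OCOC)c2[K])cc1 | intermediate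
18 | potassium (2S)-2-[4-(geranyloxy)phenyl]-4-[methoxy(methyl)amino]-5,7-bis(methoxymethoxy)chroman-4-olate (both C4 epimers) | CC(C)=CCC/C(C)=C/COc1ccc([C@@H]2CC([O-])(N(C)OC)c3c(OCOC)cc(OCOC)cc3O2)cc1.[K+] | intermediate
19 | (2S)-2-[4-(geranyloxy)phenyl]-5,7-bis(methoxymethoxy)chroman-4-one | CC(C)=CCC/C(C)=C/COc1ccc([C@@H]2CC(=O)c3c(OCOC)cc(OCOC)cc3O2)cc1 | intermediate
20 | (2S)-2-(4-{[(2E)-3,7-dimethylocta-2,6-dien-1-yl]oxy}phenyl)-5,7-dihydroxychroman-4-one | CC(C)=CCC/C(C)=C/COc1ccc([C@@H]2CC(=O)c3c(O)cc(O)cc3O2)cc1 | target

**Step count and risks**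

Total step count: 9. Longest linear sequence: 6 steps (steps 4 to 9, from methyl 4-hydroxybenzoate); the aryne branch (steps 1 to 3) joins at step 8.

Steps most likely to fail:

1. Step 8 (proposed new method). The aryl anion may abstract a proton (from the amide α-CH2, followed by β-elimination of the aryloxide, or from traces of water) before it reaches the carbonyl, so that only O-arylation or fragmentation occurs. The hemiaminal alkoxide may also collapse early, after which base-induced opening of ring C would erode the configuration at C2, and the aryne may undergo an ene reaction with the geranyl alkenes. Fallback with known chemistry, setting out from 12 and using 3, and rejoining the route at 19: the reduction of step 6 is run with the enantiomeric catalyst RuCl(p-cymene)[(R,R)-TsDPEN] to give (3R)-3-[4-(geranyloxy)phenyl]-3-hydroxy-N-methoxy-N-methylpropanamide F1. This is converted with n-BuLi (1 equiv, THF, −78 °C) into its lithium alkoxide F2 and treated with lithium 2-lithio-3,5-bis(methoxymethoxy)phenoxide F3 (from 3 and n-BuLi, 2 equiv, THF, −78 °C), which adds to the Weinreb amide. NH4Cl work-up should give (3R)-3-[4-(geranyloxy)phenyl]-3-hydroxy-1-[2-hydroxy-4,6-bis(methoxymethoxy)phenyl]propan-1-one F4. Mitsunobu cyclisation (PPh3, diisopropyl azodicarboxylate, THF, 0 °C) then closes the O1–C2 bond with inversion at C2 to give 19.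

2. Step 9. Acid may ionise the geranyl aryl ether or add methanol or HCl across the trisubstituted alkenes before the less labile C7 acetal is cleaved, and ionisation of the electron-rich benzylic C2–O bond could erode the configuration. Fallback without protic acid, setting out from 19 and ending at 20: TMSOTf/2,2'-bipyridyl (CH2Cl2, 0 °C) exchanges both aryl MOM ethers for silyl ethers to give (2S)-2-[4-(geranyloxy)phenyl]-5,7-bis(trimethylsilyloxy)chroman-4-one F5, which is hydrolysed with water at neutral pH to the target 20.

3. Step 2. Bromination may occur para to the hydroxyl (between the two acetals) or twice, giving material that cannot be carried to 6. Fallback by directed ortho-metalation, setting out from 2 and rejoining at 6 (replacing steps 2 and 3): 2 is converted with Et2NCOCl/NaH (THF) into 3,5-bis(methoxymethoxy)phenyl N,N-diethylcarbamate F6. s-BuLi/TMEDA (THF, −78 °C) lithiates ortho to the carbamate (both ortho positions are equivalent and each is flanked by a MOM ether) to give the aryllithium F7, which is quenched with TMSCl to give 3,5-bis(methoxymethoxy)-2-(trimethylsilyl)phenyl N,N-diethylcarbamate F8. LiAlH4 (THF, 0 °C) releases 3,5-bis(methoxymethoxy)-2-(trimethylsilyl)phenol F9, and Tf2O/pyridine (CH2Cl2, 0 °C) gives 6.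

**Further compounds**

F1 | step 8 | (3R)-3-[4-(geranyloxy)phenyl]-3-hydroxy-N-methoxy-N-methylpropanamide | CC(C)=CCC/C(C)=C/COc1ccc([C@@H](CC(=O)N(C)OC)O)cc1
F2 | step 8 | lithium alkoxide of F1 | CC(C)=CCC/C(C)=C/COc1ccc([C@@H](CC(=O)N(C)OC)[O-])cc1.[Li+]
F3 | step 8 | lithium 2-lithio-3,5-bis(methoxymethoxy)phenoxide | [Li]c1c([O-])cc(OCOC)cc1OCOC.[Li+]
F4 | step 8 | (3R)-3-[4-(geranyloxy)phenyl]-3-hydroxy-1-[2-hydroxy-4,6-bis(methoxymethoxy)phenyl]propan-1-one | CC(C)=CCC/C(C)=C/COc1ccc([C@@H](CC(=O)c2c(O)cc(OCOC)cc2OCOC)O)cc1
F5 | step 9 | (2S)-2-[4-(geranyloxy)phenyl]-5,7-bis(trimethylsilyloxy)chroman-4-one | CC(C)=CCC/C(C)=C/COc1ccc([C@@H]2CC(=O)c3c(O[Si](C)(C)C)cc(O[Si](C)(C)C)cc3O2)cc1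
F6 | step 2 | 3,5-bis(methoxymethoxy)phenyl N,N-diethylcarbamate | CCN(CC)C(=O)Oc1cc(OCOC)cc(OCOC)c1
F7 | step 2 | 2-lithio-3,5-bis(methoxymethoxy)phenyl N,N-diethylcarbamate | CCN(CC)C(=O)Oc1cc(OCOC)cc(OCOC)c1[Li]
F8 | step 2 | 3,5-bis(methoxymethoxy)-2-(trimethylsilyl)phenyl N,N-diethylcarbamate | CCN(CC)C(=O)Oc1cc(OCOC)cc(OCOC)c1[Si](C)(C)C
F9 | step 2 | 3,5-bis(methoxymethoxy)-2-(trimethylsilyl)phenol | Oc1cc(OCOC)cc(OCOC)c1[Si](C)(C)C
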